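**Retrosynthetic overview**

1. Target 24 ⇒ (desilylation) 23 ⇒ C10–C11 bond, made in a one-pot three-component union of ring A diyne 9, a methyl group from Me3Al and the C26 iodide 21 (Zr-catalysed syn-methylalumination of C9≡C10, then Pd/Zn alkenyl–alkenyl coupling).
2. Enabling feature: C9 carries a methyl and no H, C10 carries one H, the methyl is cis to C11 (9E), and C8 is an sp carbon of the C7≡C8 alkyne on C6 of ring A. C9=C10 is therefore the retron of a syn Me–Al addition to the terminal alkyne of a ring A buta-1,3-diyne, whose internal alkyne is shielded by the C1 gem-dimethyl and C5 methyl groups.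
3. 21 ⇒ the same operation on ring B diyne 17 with the symmetric C12 diiodide 19 (double Takai olefination of C10 dialdehyde 18).
4. 9 ⇐ (4R,6R)-actinol 1 (enol triflate, Negishi alkynylation). 17 ⇐ ketoisophorone 10 (asymmetric transfer hydrogenation sets C3'; alkynyl addition and oxidative 1,3-transposition put the diyne on C6' and a carbonyl on C4'; hydride reduction sets C4' cis to C3'). Both rings take their C4 unit from one batch of lithium diynide 6, made from 5.
5. No ring is formed: rings A and B are carried in from 1 and 10. Order of work: ring A (steps 1–5, step 3 giving the diynide used for both rings), ring B (steps 6–12), chain (steps 13–15), desilylation (step 16).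

Key step: step 15

Assumption: carotenoid numbering is used, unprimed for the half with ring A (the 3-hydroxy ring) and primed for the half with ring B (the 3',4'-dihydroxy ring); 1, 5, 10 and 18 are taken as catalogue chemicals, the solution of 6 from step 3 is made as one titrated batch and divided between steps 4 and 8, and all polyenes are handled under argon in dim light.

**Route**

Step 1
Reactants: 1 (4R,6R)-4-hydroxy-2,2,6-trimethylcyclohexan-1-one
Product: 2 (4R,6R)-4-[(tert-butyldimethylsilyl)oxy]-2,2,6-trimethylcyclohexan-1-one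
Conditions: TBSCl, imidazole, DMF, rt
Reagents that add atoms: tert-butyldimethylsilyl chloride, CC(C)(C)[Si](C)(C)Cl
Why: Silylation of an unhindered secondary alcohol (silyl ether protection) that touches neither stereocentre.

Step 2
Reactants: 2 (4R,6R)-4-[(tert-butyldimethylsilyl)oxy]-2,2,6-trimethylcyclohexan-1-one
Product: 4 (4R)-4-[(tert-butyldimethylsilyl)oxy]-2,6,6-trimethylcyclohex-1-en-1-yl trifluoromethanesulfonate, via lithium enolate 3 (not isolated)
Conditions: LiN(i-Pr)2 (LDA), THF, −78 to 0 °C; PhNTf2, −78 °C to rt; aq NH4Cl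
Reagents that add atoms: N-phenylbis(trifluoromethanesulfonimide), O=S(=O)(N(c1ccccc1)S(=O)(=O)C(F)(F)F)C(F)(F)F
Why: Only C6–H is enolisable (C2 is quaternary), so a single tetrasubstituted enolate forms and is trapped on oxygen (enol triflate formation); the silyloxy group is γ to the carbonyl and cannot be eliminated, and the carbinol centre is untouched.

Step 3
Reactants: 5 1,4-bis(trimethylsilyl)buta-1,3-diyne
Product: 6 lithium (trimethylsilyl)butadiynide, kept as a solution in Et2O/THF under argon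
Conditions: MeLi·LiBr (0.95 equiv), Et2O, rt; diluted with THF, titrated, held at −20 °C and divided between steps 4 and 8
Reagents that add atoms: methyllithium, [Li]C
Why: Methyllithium attacks one silicon and cleaves a single alkynyl C–Si bond (desilylative metalation), the anionic diynide formed deactivating the remaining silyl group toward a second cleavage, so one batch of the mono-lithio diyne serves both ring syntheses.

Step 4
Reactants: 4 (4R)-4-[(tert-butyldimethylsilyl)oxy]-2,6,6-trimethylcyclohex-1-en-1-yl trifluoromethanesulfonate; 6 lithium (trimethylsilyl)butadiynide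
Product: 8 tert-butyldimethyl({(1R)-3,5,5-trimethyl-4-[4-(trimethylsilyl)buta-1,3-diyn-1-yl]cyclohex-3-en-1-yl}oxy)silane, via bromozinc (trimethylsilyl)butadiynide 7 (not isolated)
Conditions: 6 (1.3 equiv, solution from step 3), ZnBr2 (1.4 equiv), THF, 0 °C; then 4, Pd(PPh3)4 (5 mol%), THF, rt to 50 °C
Reagents that add atoms: none
Why: Zinc exchange of 6 gives 7, and zerovalent palladium inserts into the C–OTf bond of 4 and couples with 7 (Negishi alkynylation of an alkenyl triflate), the zinc reagent avoiding copper-mediated diyne homocoupling on this hindered triflate.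

Step 5
Reactants: 8 tert-butyldimethyl({(1R)-3,5,5-trimethyl-4-[4-(trimethylsilyl)buta-1,3-diyn-1-yl]cyclohex-3-en-1-yl}oxy)silane
Product: 9 {[(1R)-4-(buta-1,3-diyn-1-yl)-3,5,5-trimethylcyclohex-3-en-1-yl]oxy}(tert-butyl)dimethylsilane
Conditions: K2CO3 (cat.), MeOH/THF, 0 °C to rt; used promptly as a solution
Reagents that add atoms: none
Why: Methanolysis of the alkynyl C–Si bond (protodesilylation) is much faster than cleavage of the secondary silyl ether, giving the terminal diyne needed for carbometalation.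

Step 6
Reactants: 10 2,6,6-trimethylcyclohex-2-ene-1,4-dione (ketoisophorone)
Product: 11 (4S)-4-hydroxy-2,6,6-trimethylcyclohex-2-en-1-one
Conditions: RuCl(p-cymene)[(S,S)-TsDPEN] (0.5 mol%), KOH (1 mol%), i-PrOH, rt
Reagents that add atoms: none
Why: Noyori asymmetric transfer hydrogenation reduces the less hindered C4 carbonyl (C1 is flanked by the gem-dimethyl carbon and the methyl-bearing alkene carbon), and the (S,S)-ligand is expected, on the model in which the alkenyl side takes the place of an aryl group, to give the 4S carbinol, the future C3' (the antipodal ligand would be used if the sense proved opposite).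

Step 7
Reactants: 11 (4S)-4-hydroxy-2,6,6-trimethylcyclohex-2-en-1-one
Product: 12 (4S)-4-[(tert-butyldimethylsilyl)oxy]-2,6,6-trimethylcyclohex-2-en-1-one
Conditions: TBSCl, imidazole, DMF, rt
Reagents that add atoms: tert-butyldimethylsilyl chloride, CC(C)(C)[Si](C)(C)Cl
Why: Silyl ether protection of the allylic alcohol under near-neutral conditions that do not epimerise the γ-stereocentre.

Step 8
Reactants: 12 (4S)-4-[(tert-butyldimethylsilyl)oxy]-2,6,6-trimethylcyclohex-2-en-1-one; 6 lithium (trimethylsilyl)butadiynide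
Product: 13 (4S)-4-[(tert-butyldimethylsilyl)oxy]-2,6,6-trimethyl-1-[4-(trimethylsilyl)buta-1,3-diyn-1-yl]cyclohex-2-en-1-ol (mixture of C1 epimers)
Conditions: 6 (1.3 equiv, solution from step 3), THF, −78 °C; then 12, −78 to 0 °C; aq NH4Cl
Reagents that add atoms: none
Why: 1,2-addition of a weakly basic alkynyllithium to a carbonyl that has no α-hydrogen on either side, so the C4 centre is not at risk; the new carbinol centre forms as a mixture and is erased in step 9.

Step 9
Reactants: 13 (4S)-4-[(tert-butyldimethylsilyl)oxy]-2,6,6-trimethyl-1-[4-(trimethylsilyl)buta-1,3-diyn-1-yl]cyclohex-2-en-1-ol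
Product: 14 (6S)-6-[(tert-butyldimethylsilyl)oxy]-2,4,4-trimethyl-3-[4-(trimethylsilyl)buta-1,3-diyn-1-yl]cyclohex-2-en-1-one
Conditions: pyridinium chlorochromate (C5H5NH)[CrO3Cl], powdered 4 Å molecular sieves, CH2Cl2, rt
Reagents that add atoms: pyridinium chlorochromate, [O-][Cr](=O)(=O)Cl.c1cc[nH+]cc1
Why: Babler–Dauben oxidative transposition: the tertiary allylic chromate ester shifts [3,3] to the secondary allylic position and is oxidised by hexavalent chromium to the enone, which puts oxygen on the future C4' and the diyne on the tetrasubstituted C5'=C6' alkene without involving the silyloxy centre.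

Step 10
Reactants: 14 (6S)-6-[(tert-butyldimethylsilyl)oxy]-2,4,4-trimethyl-3-[4-(trimethylsilyl)buta-1,3-diyn-1-yl]cyclohex-2-en-1-one
Product: 15 (1R,6S)-6-[(tert-butyldimethylsilyl)oxy]-2,4,4-trimethyl-3-[4-(trimethylsilyl)buta-1,3-diyn-1-yl]cyclohex-2-en-1-ol
Conditions: LiBH(s-Bu)3, THF, −78 °C; aq NH4Cl
Reagents that add atoms: none
Why: 1,2-reduction of a β,β-disubstituted enone by a bulky trialkylborohydride, which attacks along the equatorial trajectory and should give the pseudo-axial alcohol cis to the pseudo-equatorial C3' silyloxy group (substrate control, 4'R).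

Step 11
Reactants: 15 (1R,6S)-6-[(tert-butyldimethylsilyl)oxy]-2,4,4-trimethyl-3-[4-(trimethylsilyl)buta-1,3-diyn-1-yl]cyclohex-2-en-1-ol
Product: 16 {4-[(3R,4S)-3,4-bis[(tert-butyldimethylsilyl)oxy]-2,6,6-trimethylcyclohex-1-en-1-yl]buta-1,3-diyn-1-yl}trimethylsilane
Conditions: TBSOTf, 2,6-lutidine, CH2Cl2, −78 to 0 °C
Reagents that add atoms: tert-butyldimethylsilyl trifluoromethanesulfonate, CC(C)(C)[Si](C)(C)OS(=O)(=O)C(F)(F)F
Why: The silyl triflate with a hindered base silylates the crowded allylic alcohol without ionising it (silyl ether protection), giving one kind of protecting group on all three oxygens of the target.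

Step 12
Reactants: 16 {4-[(3R,4S)-3,4-bis[(tert-butyldimethylsilyl)oxy]-2,6,6-trimethylcyclohex-1-en-1-yl]buta-1,3-diyn-1-yl}trimethylsilane
Product: 17 (3R,4S)-1-(buta-1,3-diyn-1-yl)-3,4-bis[(tert-butyldimethylsilyl)oxy]-2,6,6-trimethylcyclohex-1-ene
Conditions: K2CO3 (cat.), MeOH/THF, 0 °C; used promptly as a solution
Reagents that add atoms: none
Why: Selective protodesilylation of the alkynylsilane in the presence of two secondary silyl ethers.

Step 13
Reactants: 18 (2E,4E,6E)-2,7-dimethylocta-2,4,6-trienedial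
Product: 19 (1E,3E,5E,7E,9E)-1,10-diiodo-3,8-dimethyldeca-1,3,5,7,9-pentaene
Conditions: CrCl2 (12 equiv), CHI3 (4 equiv), THF/1,4-dioxane, 0 °C to rt, dark
Reagents that add atoms: iodoform, IC(I)I
Why: Takai iodo-olefination at both formyl groups: the gem-dichromium species formed from CHI3 and divalent chromium adds to each aldehyde and eliminates to the (E)-alkenyl iodide, the α-methyl enal termini favouring E.

Step 14
Reactants: 17 (3R,4S)-1-(buta-1,3-diyn-1-yl)-3,4-bis[(tert-butyldimethylsilyl)oxy]-2,6,6-trimethylcyclohex-1-ene; 19 (1E,3E,5E,7E,9E)-1,10-diiodo-3,8-dimethyldeca-1,3,5,7,9-pentaene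
Product: 21 (3R,4S)-3,4-bis[(tert-butyldimethylsilyl)oxy]-1-[(3E,5E,7E,9E,11E,13E)-14-iodo-3,7,12-trimethyltetradeca-3,5,7,9,11,13-hexaen-1-yn-1-yl]-2,6,6-trimethylcyclohex-1-ene, via alkenylalane 20 (not isolated)
Conditions: Me3Al (3 equiv), Cp2ZrCl2 (0.5 equiv), CH2Cl2, 0 °C to rt; volatiles removed in vacuo; then 19 (3 equiv), ZnCl2 (0.5 equiv), Pd2(dba)3 (2.5 mol%), P(2-furyl)3 (10 mol%), THF, rt, dark
Reagents that add atoms: trimethylaluminium, C[Al](C)C
Why: The same tandem as the key step (Negishi Zr-catalysed syn-methylalumination of the terminal alkyne, then Pd/Zn-catalysed alkenyl–alkenyl coupling with retention at both partners) sets the 9'E alkene and the C10'–C11' bond, while the threefold excess of 19 is meant to hold the reaction at mono-substitution and unreacted 19 is to be recovered.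

Step 15
Reactants: 9 {[(1R)-4-(buta-1,3-diyn-1-yl)-3,5,5-trimethylcyclohex-3-en-1-yl]oxy}(tert-butyl)dimethylsilane; 21 (3R,4S)-3,4-bis[(tert-butyldimethylsilyl)oxy]-1-[(3E,5E,7E,9E,11E,13E)-14-iodo-3,7,12-trimethyltetradeca-3,5,7,9,11,13-hexaen-1-yn-1-yl]-2,6,6-trimethylcyclohex-1-ene
Product: 23 (all-E)-(3R,3'S,4'R)-3,3',4'-tris[(tert-butyldimethylsilyl)oxy]-7,8,7',8'-tetradehydro-β,β-carotene, via alkenylalane 22 (not isolated)
Conditions: 9 (1.3 equiv), Me3Al (3 equiv), Cp2ZrCl2 (0.5 equiv), CH2Cl2, 0 °C to rt; volatiles removed in vacuo; then 21 (1.0 equiv), ZnCl2 (0.5 equiv), Pd2(dba)3 (2.5 mol%), P(2-furyl)3 (10 mol%), THF, rt, dark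
Reagents that add atoms: trimethylaluminium, C[Al](C)C
Why: Cp2ZrCl2 and Me3Al form a cationic methylzirconocene–aluminate that adds methyl and metal syn across the terminal C9≡C10 triple bond of 9 with methyl on the internal carbon, Zr-to-Al exchange gives the (E)-alkenylalane 22, and this transfers its alkenyl group through zinc to the alkenylpalladium iodide formed by oxidative addition of zerovalent palladium into the C11–I bond of 21, after which reductive elimination forms the C10–C11 bond. The closest known reaction type is the Negishi tandem of Zr-catalysed methylalumination and Pd/Zn-catalysed alkenyl–alkenyl cross-coupling, known for terminal enynes and 1,3-diynes in isoprenoid polyene work. No ring is closed and no stereocentre is created; the stereo-element set is the 9E geometry of C9=C10, fixed by the syn addition (C9-methyl cis to C11) and kept by the stereoretentive coupling, which also keeps the 11E geometry of 21. The step needs regioselectivity (methyl to C9, aluminium to C10), secured by the terminal position of the alkyne, and site selectivity for C9≡C10 over the internal C7≡C8 alkyne, secured by the flanking C1 gem-dimethyl and C5 methyl groups of ring A and by the much lower rate of internal alkynes. Alkenyl transfer from aluminium and zinc is faster than methyl transfer, and excess Me3Al is removed before 21 is added, so the iodide should be consumed by 22 only; the three silyl ethers, the C7'≡C8' alkyne and the polyene are inert to both stages.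

Step 16
Reactants: 23 (all-E)-(3R,3'S,4'R)-3,3',4'-tris[(tert-butyldimethylsilyl)oxy]-7,8,7',8'-tetradehydro-β,β-carotene
Product: 24 (all-E)-(3R,3'S,4'R)-7,8,7',8'-tetradehydro-β,β-carotene-3,3',4'-triol (CNP0323983.1)
Conditions: Bu4NF (6 equiv), THF, 0 °C to rt, dark
Reagents that add atoms: none
Why: Fluoride cleaves the three Si–O bonds under non-acidic conditions (silyl ether deprotection), which avoids ionisation at the allylic C4' oxygen and leaves the decaene-diyne chromophore and the three stereocentres untouched.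

**Compound list**

1 | (4R,6R)-4-hydroxy-2,2,6-trimethylcyclohexan-1-one (actinol) | C[C@H]1C(=O)C(C)(C)C[C@H](O)C1 | starting material
2 | (4R,6R)-4-[(tert-butyldimethylsilyl)oxy]-2,2,6-trimethylcyclohexan-1-one | C[C@H]1C(=O)C(C)(C)C[C@H](O[Si](C)(C)C(C)(C)C)C1 | intermediate
3 | lithium (4R)-4-[(tert-butyldimethylsilyl)oxy]-2,6,6-trimethylcyclohex-1-en-1-olate | CC1=C(O[Li])C(C)(C)C[C@H](O[Si](C)(C)C(C)(C)C)C1 | intermediate (not isolated)
4 | (4R)-4-[(tert-butyldimethylsilyl)oxy]-2,6,6-trimethylcyclohex-1-en-1-yl trifluoromethanesulfonate | CC1=C(OS(=O)(=O)C(F)(F)F)C(C)(C)C[C@H](O[Si](C)(C)C(C)(C)C)C1 | intermediate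
5 | 1,4-bis(trimethylsilyl)buta-1,3-diyne | C[Si](C)(C)C#CC#C[Si](C)(C)C | starting material
6 | lithium (trimethylsilyl)butadiynide (solution in Et2O/THF) | [Li]C#CC#C[Si](C)(C)C | intermediate
7 | bromozinc (trimethylsilyl)butadiynide | Br[Zn]C#CC#C[Si](C)(C)C | intermediate (not isolated)
8 | tert-butyldimethyl({(1R)-3,5,5-trimethyl-4-[4-(trimethylsilyl)buta-1,3-diyn-1-yl]cyclohex-3-en-1-yl}oxy)silane | CC1=C(C#CC#C[Si](C)(C)C)C(C)(C)C[C@H](O[Si](C)(C)C(C)(C)C)C1 | intermediate
9 | {[(1R)-4-(buta-1,3-diyn-1-yl)-3,5,5-trimethylcyclohex-3-en-1-yl]oxy}(tert-butyl)dimethylsilane (ring A diyne) | CC1=C(C#CC#C)C(C)(C)C[C@H](O[Si](C)(C)C(C)(C)C)C1 | intermediate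
10 | 2,6,6-trimethylcyclohex-2-ene-1,4-dione (ketoisophorone) | CC1=CC(=O)CC(C)(C)C1=O | starting material
11 | (4S)-4-hydroxy-2,6,6-trimethylcyclohex-2-en-1-one | CC1=C[C@@H](O)CC(C)(C)C1=O | intermediate
12 | (4S)-4-[(tert-butyldimethylsilyl)oxy]-2,6,6-trimethylcyclohex-2-en-1-one | CC1=C[C@@H](O[Si](C)(C)C(C)(C)C)CC(C)(C)C1=O | intermediate
13 | (4S)-4-[(tert-butyldimethylsilyl)oxy]-2,6,6-trimethyl-1-[4-(trimethylsilyl)buta-1,3-diyn-1-yl]cyclohex-2-en-1-ol (C1 epimers) | CC1=C[C@@H](O[Si](C)(C)C(C)(C)C)CC(C)(C)C1(O)C#CC#C[Si](C)(C)C | intermediate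
14 | (6S)-6-[(tert-butyldimethylsilyl)oxy]-2,4,4-trimethyl-3-[4-(trimethylsilyl)buta-1,3-diyn-1-yl]cyclohex-2-en-1-one | C[Si](C)(C)C#CC#CC1=C(C)C(=O)[C@@H](O[Si](C)(C)C(C)(C)C)CC1(C)C | intermediate
15 | (1R,6S)-6-[(tert-butyldimethylsilyl)oxy]-2,4,4-trimethyl-3-[4-(trimethylsilyl)buta-1,3-diyn-1-yl]cyclohex-2-en-1-ol (cis) | C[Si](C)(C)C#CC#CC1=C(C)[C@@H](O)[C@@H](O[Si](C)(C)C(C)(C)C)CC1(C)C | intermediate
16 | {4-[(3R,4S)-3,4-bis[(tert-butyldimethylsilyl)oxy]-2,6,6-trimethylcyclohex-1-en-1-yl]buta-1,3-diyn-1-yl}trimethylsilane | C[Si](C)(C)C#CC#CC1=C(C)[C@@H](O[Si](C)(C)C(C)(C)C)[C@@H](O[Si](C)(C)C(C)(C)C)CC1(C)C | intermediate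
17 | (3R,4S)-1-(buta-1,3-diyn-1-yl)-3,4-bis[(tert-butyldimethylsilyl)oxy]-2,6,6-trimethylcyclohex-1-ene (ring B diyne) | C#CC#CC1=C(C)[C@@H](O[Si](C)(C)C(C)(C)C)[C@@H](O[Si](C)(C)C(C)(C)C)CC1(C)C | intermediate
18 | (2E,4E,6E)-2,7-dimethylocta-2,4,6-trienedial | O=C/C(C)=C/C=C/C=C(C)/C=O | starting material
19 | (1E,3E,5E,7E,9E)-1,10-diiodo-3,8-dimethyldeca-1,3,5,7,9-pentaene | I/C=C/C(C)=C/C=C/C=C(C)/C=C/I | intermediate
20 | dimethyl{(1E)-4-[(3R,4S)-3,4-bis[(tert-butyldimethylsilyl)oxy]-2,6,6-trimethylcyclohex-1-en-1-yl]-2-methylbut-1-en-3-yn-1-yl}alane | C[Al](C)/C=C(\C)C#CC1=C(C)[C@@H](O[Si](C)(C)C(C)(C)C)[C@@H](O[Si](C)(C)C(C)(C)C)CC1(C)C | intermediate (not isolated)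
21 | (3R,4S)-3,4-bis[(tert-butyldimethylsilyl)oxy]-1-[(3E,5E,7E,9E,11E,13E)-14-iodo-3,7,12-trimethyltetradeca-3,5,7,9,11,13-hexaen-1-yn-1-yl]-2,6,6-trimethylcyclohex-1-ene (C26 iodide) | I/C=C/C(C)=C/C=C/C=C(C)/C=C/C=C(\C)C#CC1=C(C)[C@@H](O[Si](C)(C)C(C)(C)C)[C@@H](O[Si](C)(C)C(C)(C)C)CC1(C)C | intermediate
22 | dimethyl{(1E)-4-[(4R)-4-[(tert-butyldimethylsilyl)oxy]-2,6,6-trimethylcyclohex-1-en-1-yl]-2-methylbut-1-en-3-yn-1-yl}alane | CC1=C(C#C/C(C)=C/[Al](C)C)C(C)(C)C[C@H](O[Si](C)(C)C(C)(C)C)C1 | intermediate (not isolated)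
23 | (all-E)-(3R,3'S,4'R)-3,3',4'-tris[(tert-butyldimethylsilyl)oxy]-7,8,7',8'-tetradehydro-β,β-carotene | CC1=C(C#C/C(C)=C/C=C/C(C)=C/C=C/C=C(C)/C=C/C=C(\C)C#CC2=C(C)[C@@H](O[Si](C)(C)C(C)(C)C)[C@@H](O[Si](C)(C)C(C)(C)C)CC2(C)C)C(C)(C)C[C@H](O[Si](C)(C)C(C)(C)C)C1 | intermediate
24 | (all-E)-(3R,3'S,4'R)-7,8,7',8'-tetradehydro-β,β-carotene-3,3',4'-triol (CNP0323983.1) | CC1=C(C#C/C(C)=C/C=C/C(C)=C/C=C/C=C(C)/C=C/C=C(\C)C#CC2=C(C)[C@@H](O)[C@@H](O)CC2(C)C)C(C)(C)C[C@H](O)C1 | target

**Summary**

Total step count: 16. Longest linear sequence: 10 steps (steps 6–12, 14, 15, 16).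

Steps most likely to fail:

1. Step 15. In the one-pot sequence the alkenyl group may pass too slowly from aluminium and zinc to palladium, so that methyl transfer, homocoupling and decay of the light- and metal-sensitive iodide compete; metalation of the acidic diyne C–H by Me3Al may also lower the amount of alane. Fallback, setting out from 9 and returning at 23: 9 is methylaluminated as in step 15 and alane 22 is quenched with I2 (THF, −30 °C) to give the isolable (E)-alkenyl iodide F1. Iodine–lithium exchange (t-BuLi, Et2O, −78 °C) and trapping with 2-isopropoxy-4,4,5,5-tetramethyl-1,3,2-dioxaborolane should give the pinacol alkenylboronate F2. Purified F2 is joined to 21 by Suzuki–Miyaura coupling (Pd(PPh3)4, aq KOH, THF, rt, dark) to give 23, so the same C10–C11 bond is formed from a defined, stoichiometric boron nucleophile.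

2. Step 14. The second C–I terminus of 19, or that of product 21, may enter the coupling, so that a doubly substituted symmetric by-product forms and 21 is eroded or hard to separate from recovered 19. Fallback, setting out from 17 and returning at 21, with no symmetric bis-electrophile: alane 20 is turned into its aluminate with n-BuLi and trapped with paraformaldehyde to give the (E)-allylic alcohol F3. Appel bromination (CBr4, PPh3, CH2Cl2, −20 °C) gives the allylic bromide F4, and Michaelis–Arbuzov reaction with P(OEt)3 (90 °C) gives the diethyl phosphonate F5. Horner–Wadsworth–Emmons olefination with an excess of dial 18 (NaN(SiMe3)2, THF, −78 to 0 °C) gives the C25 aldehyde F6, and Takai iodo-olefination (CrCl2, CHI3, THF/dioxane) gives 21.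

3. Step 10. Hydride delivery may show poor facial selectivity (axial attack leading to the trans-alcohol) or stray into conjugate reduction of the enyne ketone. Fallback, setting out from 14 and returning at 17: Luche reduction (NaBH4, CeCl3·7H2O, MeOH, −40 °C), which favours axial attack, is used to make the trans-alcohol F7 on purpose. Mitsunobu inversion (4-nitrobenzoic acid, PPh3, DIAD, toluene, 0 °C) gives the cis 4-nitrobenzoate F8. K2CO3 in MeOH removes the ester and the alkynylsilane together to give the cis-alcohol with a terminal diyne F9 (silyl migration between the two cis oxygens is of no consequence), and TBSOTf/2,6-lutidine gives 17.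

**Further compounds**

F1 | step 15 | tert-butyl({(1R)-4-[(3E)-4-iodo-3-methylbut-3-en-1-yn-1-yl]-3,5,5-trimethylcyclohex-3-en-1-yl}oxy)dimethylsilane | CC1=C(C#C/C(C)=C/I)C(C)(C)C[C@H](O[Si](C)(C)C(C)(C)C)C1
F2 | step 15 | tert-butyldimethyl({(1R)-3,5,5-trimethyl-4-[(3E)-3-methyl-4-(4,4,5,5-tetramethyl-1,3,2-dioxaborolan-2-yl)but-3-en-1-yn-1-yl]cyclohex-3-en-1-yl}oxy)silane | CC1=C(C#C/C(C)=C/B2OC(C)(C)C(C)(C)O2)C(C)(C)C[C@H](O[Si](C)(C)C(C)(C)C)C1
F3 | step 14 | (2E)-5-[(3R,4S)-3,4-bis[(tert-butyldimethylsilyl)oxy]-2,6,6-trimethylcyclohex-1-en-1-yl]-3-methylpent-2-en-4-yn-1-ol | OC/C=C(\C)C#CC1=C(C)[C@@H](O[Si](C)(C)C(C)(C)C)[C@@H](O[Si](C)(C)C(C)(C)C)CC1(C)C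
F4 | step 14 | (3R,4S)-1-[(3E)-5-bromo-3-methylpent-3-en-1-yn-1-yl]-3,4-bis[(tert-butyldimethylsilyl)oxy]-2,6,6-trimethylcyclohex-1-ene | BrC/C=C(\C)C#CC1=C(C)[C@@H](O[Si](C)(C)C(C)(C)C)[C@@H](O[Si](C)(C)C(C)(C)C)CC1(C)C
F5 | step 14 | diethyl {(2E)-5-[(3R,4S)-3,4-bis[(tert-butyldimethylsilyl)oxy]-2,6,6-trimethylcyclohex-1-en-1-yl]-3-methylpent-2-en-4-yn-1-yl}phosphonate | CCOP(=O)(OCC)C/C=C(\C)C#CC1=C(C)[C@@H](O[Si](C)(C)C(C)(C)C)[C@@H](O[Si](C)(C)C(C)(C)C)CC1(C)C
F6 | step 14 | (2E,4E,6E,8E,10E)-13-[(3R,4S)-3,4-bis[(tert-butyldimethylsilyl)oxy]-2,6,6-trimethylcyclohex-1-en-1-yl]-2,7,11-trimethyltrideca-2,4,6,8,10-pentaen-12-ynal | O=C/C(C)=C/C=C/C=C(C)/C=C/C=C(\C)C#CC1=C(C)[C@@H](O[Si](C)(C)C(C)(C)C)[C@@H](O[Si](C)(C)C(C)(C)C)CC1(C)C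
F7 | step 10 | (1S,6S)-6-[(tert-butyldimethylsilyl)oxy]-2,4,4-trimethyl-3-[4-(trimethylsilyl)buta-1,3-diyn-1-yl]cyclohex-2-en-1-ol (trans) | C[Si](C)(C)C#CC#CC1=C(C)[C@H](O)[C@@H](O[Si](C)(C)C(C)(C)C)CC1(C)C
F8 | step 10 | (1R,6S)-6-[(tert-butyldimethylsilyl)oxy]-2,4,4-trimethyl-3-[4-(trimethylsilyl)buta-1,3-diyn-1-yl]cyclohex-2-en-1-yl 4-nitrobenzoate | C[Si](C)(C)C#CC#CC1=C(C)[C@@H](OC(=O)c2ccc(cc2)[N+](=O)[O-])[C@@H](O[Si](C)(C)C(C)(C)C)CC1(C)C
F9 | step 10 | (1R,6S)-3-(buta-1,3-diyn-1-yl)-6-[(tert-butyldimethylsilyl)oxy]-2,4,4-trimethylcyclohex-2-en-1-ol | C#CC#CC1=C(C)[C@@H](O)[C@@H](O[Si](C)(C)C(C)(C)C)CC1(C)C
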